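In a one-step world a product simply grows, so its yield follows from how far the step has run. Here the first nucleophile that makes the target also destroys it, so I followed how long the two stand together.

| setting | midnight | winter | dusk | blue | amber | red | violet |
|---|---|---|---|---|---|---|---|
| starting material | 0.40 M | 0.40 M | 0.40 M | 0.40 M | 0.40 M | 0.40 M | 0.40 M (fed, over 12 min) |
| first nucleophile | 1 equiv | 1 equiv | 1 equiv | 1.00 equiv | 1.00 equiv (in portions, 4, over 12 min) | 1.00 equiv (fed, over 12 min) | 1.00 equiv |
| second nucleophile | 1.2 equiv | 0.60 equiv | 0.90 equiv | 1.20 equiv | 1.20 equiv | 1.20 equiv | 1.20 equiv |
| remark | run made earlier | run made earlier | run made earlier | everything together at the start | first portion at the start, last at 12 min | all else is in the flask from the start; the feed brings no volume worth counting | all else is in the flask from the start; the feed brings no volume worth counting |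
| time |  |  |  | 15 min | 15 min | 15 min | 15 min |

| run | time / min | target / % | starting material / % |
|---|---|---|---|
| midnight | 1.33 | 28.5 | 31.5 |
| midnight | 2.00 | 32.5 | 21.4 |
| midnight | 3.00 | 31.5 | 12.4 |
| midnight | 4.00 | 29.7 | 6.0 |
| midnight | 6.00 | 26.0 | 2.8 |
| midnight | 10.0 | 25.6 | 2.7 |
| midnight | 15.0 | 24.9 | 0 |
| winter | 1.33 | 33.8 | 35.1 |
| winter | 2.00 | 37.7 | 24.7 |
| winter | 3.00 | 37.8 | 15.4 |
| winter | 5.00 | 37.3 | 7.5 |
| winter | 8.00 | 34.5 | 5.0 |
| winter | 12.0 | 36.0 | 3.0 |
| winter | 20.0 | 33.8 | 2.1 |
| dusk | 2.50 | 34.8 | 15.1 |
| dusk | 5.00 | 34.5 | 5.8 |
| dusk | 8.00 | 31.1 | 1.3 |
| dusk | 10.0 | 30.0 | 1.9 |
| dusk | 12.0 | 29.2 | 1.9 |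
| dusk | 15.0 | 29.3 | 1.8 |
| dusk | 20.0 | 28.4 | 0 |

(each reading ± 1 percentage point)

- steps under discussion: starting material <-> intermediate; first nucleophile + intermediate -> target; second nucleophile + intermediate -> other capture product; 2 second nucleophile -> self-condensation product; first nucleophile + target -> over-reaction product; starting material -> decomposition product

- the flask that comes out highest in amount of target, in percent of the starting material charged, or "all alike" when all lie within 1.5 percentage points (blue / amber / red / violet / all alike)
- target at the end, in percent of the starting material charged, blue
- target at the end, in percent of the starting material charged, amber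
- target at the end, in percent of the starting material charged, red
- target at the end, in percent of the starting material charged, violet

I began with a balance: each target costs one first nucleophile and each over-reaction product costs two. I counted that reagent as used up at 15.0 min in midnight, where starting material reads 0 %, and the target reading then gave a capture share of 62.5 %, the part of the starting material taken by first nucleophile. With that share, the midnight readings put over-reaction product at 14.3 % at 1.33 min and 29.0 % at 4.00 min, while first nucleophile left fell from 42.9 % to 12.3 % of its charge. That growth gave a reading of 0.686 min⁻¹ for the loss rate of target at full c(first nucleophile), a pseudo-first-order constant.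

For violet I counted back from the moment I supposed c(first nucleophile) to come near its end. In a final stretch I took the first nucleophile remaining as roughly equal to the target still to be made, and I let over-reaction matter once that amount, as a fraction of the starting material charged, times the loss rate times the stretch reaches one. Sending every fed starting material to target gave 34.8 %. That was the weak link, since midnight's capture share was 62.5 %, so I reforged it with the share in the feed rate. The stretch became 5.29 min, shorter than the feed, and the target became 27.5 %, the closing target: the square root of the captured feed rate over the loss rate. Blue has the charges of midnight, which read 24.9 % at 15.0 min, so I put violet higher; red and amber I did not reckon.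

The forecast differed: it chose blue, with 25 % for blue, 6 % for amber, 6 % for red and 17 % for violet, where “Late feed then stalls”.

    starting material ⇌ intermediate (K = 0.0563, k = 0.0205 s⁻¹)
    first nucleophile + intermediate → target (k = 1.75 M⁻¹ s⁻¹)
    second nucleophile + intermediate → other capture product (k = 1.33 M⁻¹ s⁻¹)
    2 second nucleophile → self-condensation product (k = 0.0206 M⁻¹ s⁻¹)
    first nucleophile + target → over-reaction product (k = 0.0251 M⁻¹ s⁻¹)
    starting material → decomposition product (k = 3.77 × 10⁻⁶ s⁻¹)

The flasks gave 23.4 % for blue, 10.6 % for amber, 6.53 % for red and 29.3 % for violet, so violet came highest. Violet ended with 0.794 % of its first nucleophile left, close to the end of that reagent which the closing target supposes, and 27.5 % stands beside 29.3 %. With the feed rate, the capture share and the loss rate held, the charge of first nucleophile does not enter the closing target, so for the neighbour of violet with 0.600 equiv I again reckoned 27.5 %. That flask gave 27.1 %, with 0.0612 % of its first nucleophile left.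

(All runs come from a simulation with made-up constants; the scatter is artificial.)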